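At the reading at 40 h you will want a number with no clock in it, so I took one from the south run before I left the bench.

all flasks: left-handed substrate 44 mM; right-handed substrate 44 mM; reagent 132 mM; racemization catalyst 0.84 mM
- south: free catalyst 130 µM; run made earlier
- flask: free catalyst 88 µM; time 40 h

- south (time / h: left-handed product / %, right-handed product / %): 0.333: 0.8, 0.1; 0.667: 1.8, 0.2; 1.50: 3.9, 0.5; 4.00: 8.7, 1.2

(standard deviation of a reading: 0.3 percentage points)

- left-handed product and right-handed product together, in percent of the left-handed substrate and right-handed substrate charged together, at 40 h
- excess of left-handed product over right-handed product in the product at 40 h
- whether the exchange between left-handed substrate and right-handed substrate keeps pace with the reaction: how far the product's excess at 40 h gets from its value without exchange to its value with instant exchange (above 80% keeps pace, below 20% hardly takes part, else lags behind)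

- free catalyst is single-handed; left-handed substrate and right-handed substrate are mirror images of each other, charged as a racemate, each of them at the stated concentration
- an excess is the difference of the two amounts in percent of their sum
- an excess is below zero if the other one leads
- no earlier run changes the charge of free catalyst; that part of a forecast is a guess

I carried the selectivity factor s, the logarithm of the fraction of left-handed substrate remaining over that of the right-handed substrate, which the south run put at 7.87 at 4.00 h. One standard deviation on the right-handed product stretched that reading from 6.28 to 10.5. Without exchange, and with free catalyst and reagent entering both rates alike, s does not depend on time.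

I solved both ends. With instant exchange the excess stays at 77.4%. Without exchange, the south pseudo-first-order constant 0.0478 h⁻¹, scaled by the catalyst charge (a guess), gave an exposure E, constant times time, of 1.29. That left 27.4% and 84.8% of the two substrates' charges, so y was 43.9% and the excess 65.4%. I committed to this end as a guess, not as something read from the south run. I distrusted y, because the constant read earlier was higher, 0.0550 h⁻¹. Add no free catalyst: the excess sinks with conversion.

The forecast gave 43% (29% to 55%), 69% and lags behind: “Slower reaction gives it more chance, so I guess partial exchange”.

The flask gave 33.8%, 65.3% and hardly takes part, 1.5% of the way.

    left-handed substrate + racemization catalyst ⇌ right-handed substrate + racemization catalyst, rate k1*[racemization catalyst]*[left-handed substrate] forward; the back reaction follows from the equilibrium constant (k = 4.20 L mol⁻¹ h⁻¹)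
    free catalyst ⇌ dormant form (K = 2.00, k = 0.0320 h⁻¹)
    reagent + free catalyst + right-handed substrate → free catalyst + right-handed product (k = 490 L² mol⁻² h⁻¹)
    racemization catalyst → spent catalyst (k = 0.150 h⁻¹)
    reagent + free catalyst + left-handed substrate → free catalyst + left-handed product (k = 3200 L² mol⁻² h⁻¹)

My y stood 10 percentage points too high, but the flask's remains, 44% and 88%, gave s = 6.33, inside the band. The neighbour charged with 0.35 mM of free catalyst kept 7.3% of its left-handed substrate. From that figure, s and its low end put the excess between 46.2% and 53.2%. The neighbour kept 66% of its right-handed substrate, gave s = 6.30, and reached 63.2% with an excess of 47.8%.

The readings were computed with made-up constants.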